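**Remark on the chemistry:** the coumarin is treated as its 4-hydroxy-2-oxo tautomer; ring A is the benzo ring, ring B the pyranone ring, and the side chain is numbered C1' to C12' outward from C3.

## Analysis of the target

The target is a 4-hydroxycoumarin, a benzo ring (ring A) fused to a 4-hydroxy-2-pyranone (ring B), with a twelve-carbon farnesyl-type chain C1' to C12' on C3 and a benzoate on the terminal allylic oxygen at C12'. It has no stereocentre; its stereochemistry lies in three trisubstituted olefins, C2'=C3', C6'=C7' and C10'=C11', all E and insulated from each other by the CH2CH2 pairs C4'–C5' and C8'–C9', so each geometry must be set or bought on its own. Ring B is a vinylogous carboxylic acid: O4–H is acidic, the O4/C3 system is an ambident nucleophile that is acylated and alkylated readily at oxygen, and under protic acid the hydroxyl adds across C2'=C3' to close a pyran. The C12' benzoate is an allylic ester that would not survive hydride, hydroxide, alkoxide or zerovalent palladium, and the 1,5-diene array is prone to acid-induced cyclisation and double-bond migration. The difficulties are therefore (a) joining C1' to C3 and not to O4, (b) three E olefins without internal control, and (c) oxidising only the terminal methyl group trans to the chain and keeping that oxygen distinguishable from O4 to the last step. The plan rests on the fact that C4' and C5' are both allylic methylenes, C4' beside C2'=C3' and C5' beside C6'=C7'. A cut between them gives two small allylic pieces whose olefins are available in simple building blocks, but both carbons are by nature electrophilic, so one must be made nucleophilic. C5' is the one to reverse, because its allyl partner C7' is fully substituted while C5' is a CH2, and this difference later directs the removal of the activating group.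

## Retrosynthetic reasoning

The O–acyl bond of the C12' benzoate in 24 is cut first, giving diol 22. The benzoate comes last because none of the earlier reagents (carbanions, hydroxide, hydride, amide base) would spare it. The forward step must acylate the primary allylic hydroxyl while the more acidic O4–H is free. Since O4 cannot be kept from reacting, both oxygens are benzoylated to 23, and the O4 benzoate, a vinylogous anhydride, is then cleaved selectively by an amine in the same flask.

Diol 22 is traced to silyl ether 21. The silyl group on O12' keeps the two oxygens apart from step 3 onwards. A fluoride-labile group is chosen so that it can be removed without acid strong enough to cyclise O4 onto C2'=C3'.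

Ring B of 21 is opened at C3–C4 to aryl ester 19, and the ester C–O bond of 19 is cut to acid 17 and methyl salicylate 18. Cutting here and not at C3–C1' avoids alkylating a preformed 4-hydroxycoumarin nucleus, where attack at O4 and allylic transposition in the electrophile compete. Instead the chain arrives with C2 and C3 attached, and 18 brings ring A, O1 and C4. The forward step needs enolate 20 of the aryl ester to condense with the neighbouring methyl ester.

Acid 17 is traced to sulfone acid 15 by restoring a phenylsulfonyl group at C5', and 15 to ethyl ester 14. The sulfonyl group is the price of the polarity reversal and is removed by palladium-catalysed hydride transfer through carboxylate 16. Because that hydride would reduce an ester, the ethyl ester is hydrolysed before this step and the aryl ester is installed after it. The removal must leave C6'=C7' in place and E.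

Ester 14 is cut at C4'–C5' into sulfone 6 and bromo ester 12. This gains convergence: 6 carries C5' to C12' with C6'=C7', C10'=C11' and the terminal oxygen, and 12 carries C2, C3 and C1' to C4' with C2'=C3'. In the forward direction the lithiated sulfone 13 must displace bromide from 12 at the primary carbon without touching the ester and without allylic transposition in either partner.

Sulfone 6 is the silyl ether of alcohol 5, which comes from geranyl phenyl sulfone 3 by allylic oxidation of the terminal methyl group trans to the chain (partly through enal 4). Sulfone 3 comes from geranyl bromide 1 and sodium benzenesulfinate 2. C6'=C7' is bought with 1, and the oxidation is done at the C10 stage, where the only other olefin is deactivated by the neighbouring sulfonyl group.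

Bromide 12 comes from allylic alcohol 11 by exchange of C–O for C–Br, and 11 from ester 9 by the same kind of allylic oxidation (partly through enal 10). Ester 9 comes from 2-methylbut-3-en-2-ol 7 by an orthoester Claisen rearrangement through ketene acetal 8. The rearrangement makes the C3–C1' bond and the γ,δ-unsaturated ester in one step from a five-carbon alcohol; C2'=C3' receives its E geometry in the oxidation.

## Alternatives that were turned down

Alternative 1: The governing disconnection is C3–C4 of ring B. Aryl ester A2, the salicylate ester of the complete chain acid (same structure as 19), is treated with LiN(SiMe3)2; its enolate at C3 attacks the adjacent methyl ester and closes ring B to give A1 (same structure as 21).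
- For: it settles attachment at carbon beyond doubt, it is an intramolecular six-membered closure driven by formation of a stabilised enolate, and it tolerates the silyl ether and the triene.
- Against: as an organising idea it says how the ring is made but not how the chain is made, and the chain is where the difficulty lies. The shortest chain source would be (2E,6E)-farnesyl bromide A3, homologated at C1' by an acetate enolate and oxidised at C12'. That oxidation must single out one of three trisubstituted olefins of nearly equal electron density, so C12' selectivity should be only moderate and the isomers hard to separate.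
- Comparison: on ring formation the two plans are equal, because the chosen route uses this same closure as step 11. On step count a route from A3 could be two or three steps shorter, since no sulfone is put on and taken off. The chosen strategy offers instead a terminal oxidation carried out on small fragments in which only one olefin is reactive, and a convergent chain assembly.

Alternative 2: The disconnection is C8'–C9', with C6'=C7' created in the same step. The secondary allylic alcohol A5, with its hydroxyl at C6' next to an isopropenyl group, is heated with the amide acetal MeC(OMe)2NMe2; the ketene N,O-acetal formed in the flask undergoes an Eschenmoser–Claisen rearrangement to the γ,δ-unsaturated amide A4.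
- For: the chair transition state places the C5' chain equatorial, so E geometry at C6'=C7' is expected with high fidelity; the conditions are neutral; two carbons are added as the olefin is made. In creating this olefin geometry, where the chosen plan only inherits it, the alternative is at least as strong.
- Against: it is linear and iterative. A5 already contains the coumarin with O4 masked as a methyl ether, so the C- versus O-attachment problem at C3 has been met earlier, and the C6' hydroxyl must be introduced site-selectively into a geranyl side chain. After A4, C10', C11', its methyl group and C12' are still missing: the amide must be reduced to the aldehyde, extended by an E-selective olefination, the resulting ester reduced in the presence of the ring B lactone, and the alcohol benzoylated. Finally the O4 methyl group, a vinylogous methyl ester, must be removed from a molecule with an allylic benzoate and an acid-sensitive 1,5-diene: nucleophilic demethylation threatens the benzoate, acidic demethylation threatens C2'=C3'.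
- Comparison: the chosen strategy needs no protection at O4 because ring B is formed late, takes all three olefins from small fragments, and uses one fragment union in place of two chain extensions on a sensitive substrate.

Alternative 3: The disconnection is C1'–C2'. Alkenyl iodide A7, carrying C2' to C12' with the terminal oxygen as a tert-butyldiphenylsilyl ether, is converted by t-BuLi and ZnBr2 into the alkenylzinc, which couples with 3-(bromomethyl)-4-methoxycoumarin A8 under Pd(PPh3)4 (Negishi coupling) to give A6.
- For: it is highly convergent, joins the chain directly to the heterocycle, proceeds with retention at the sp2 carbon so that C2'=C3' is transferred intact, and leaves no activating group to remove. On directness of the bond formation it is stronger than the sulfone union, which needs a separate desulfonylation.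
- Against: the burden moves into A7, a fourteen-carbon piece with two further E olefins, a stereodefined trisubstituted alkenyl iodide and a protected oxygen. Its preparation, including a methylmetalation of a terminal alkyne to set C2'=C3', would take more steps than 6 and 12 together. The exchange needs t-BuLi. A8 again requires the O4 methyl mask, so the end game inherits the demethylation problem of alternative 2 and adds an exchange of silyl for benzoyl.
- Comparison: the chosen plan uses two building blocks reached in three steps each from cheap materials, needs no organometallic beyond n-BuLi, and never has to unmask O4.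

Key step: step 7

## Route

Step 1
Reactants: 1 geranyl bromide; 2 sodium benzenesulfinate
Product: 3 geranyl phenyl sulfone, [(2E)-3,7-dimethylocta-2,6-dien-1-yl] phenyl sulfone
Conditions: PhSO2Na, DMF, rt
Reagents that add atoms: none
Why: The sulfinate anion is alkylated at sulfur by the primary allylic bromide (SN2) in a dipolar aprotic solvent, giving the sulfone and not the sulfinate ester; the 2E olefin of 1 is not touched.

Step 2
Reactants: 3 geranyl phenyl sulfone
Product: 5 (2E,6E)-2,6-dimethyl-8-(phenylsulfonyl)octa-2,6-dien-1-ol, via enal 4 (not isolated)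
Conditions: SeO2 (cat.), t-BuOOH, salicylic acid (cat.), CH2Cl2, rt; then NaBH4, MeOH, 0 °C
Reagents that add atoms: tert-butyl hydroperoxide CC(C)(C)OO (source of the new oxygen, relayed by selenium dioxide O=[Se]=O)
Why: SeO2-catalysed allylic oxidation (ene reaction, then [2,3]-sigmatropic shift) with t-BuOOH as terminal oxidant attacks the electron-rich isopropylidene end at the methyl group trans to the chain, which fixes the E geometry; the olefin next to the electron-poor sulfonylmethyl group reacts much more slowly, and NaBH4 returns the over-oxidised portion, enal 4, to alcohol 5 by 1,2-reduction.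

Step 3
Reactants: 5 (2E,6E)-2,6-dimethyl-8-(phenylsulfonyl)octa-2,6-dien-1-ol
Product: 6 tert-butyl{[(2E,6E)-2,6-dimethyl-8-(phenylsulfonyl)octa-2,6-dien-1-yl]oxy}dimethylsilane
Conditions: TBSCl, imidazole, DMF, 0 °C → rt
Reagents that add atoms: tert-butyldimethylsilyl chloride CC(C)(C)[Si](C)(C)Cl
Why: Standard silylation of a primary allylic alcohol; the tert-butyldimethylsilyl ether is chosen because it withstands n-BuLi at low temperature, LiOH, LiBHEt3 and LiN(SiMe3)2 and is removed by fluoride at the end.

Step 4
Reactants: 7 2-methylbut-3-en-2-ol
Product: 9 ethyl 5-methylhex-4-enoate, via mixed ketene acetal 8 (not isolated)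
Conditions: MeC(OEt)3 (excess), EtCO2H (cat.), 140 °C, EtOH distilled off
Reagents that add atoms: triethyl orthoacetate CCOC(C)(OCC)OCC
Why: Johnson–Claisen (orthoester Claisen) rearrangement: acid-catalysed exchange and loss of ethanol give ketene acetal 8, whose [3,3]-sigmatropic shift forms the bond that becomes C3–C1' and delivers the γ,δ-unsaturated ester; the new olefin carries two identical methyl groups, so no geometry arises here.

Step 5
Reactants: 9 ethyl 5-methylhex-4-enoate
Product: 11 ethyl (4E)-6-hydroxy-5-methylhex-4-enoate, via enal 10 (not isolated)
Conditions: SeO2 (cat.), t-BuOOH, CH2Cl2, rt; then NaBH4, EtOH, 0 °C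
Reagents that add atoms: tert-butyl hydroperoxide CC(C)(C)OO (source of the new oxygen, relayed by selenium dioxide O=[Se]=O)
Why: The same SeO2-catalysed allylic oxidation as in step 2, selective for the methyl group trans to the chain and hence E; the ester is inert, and NaBH4 at 0 °C reduces enal 10 to 11 without touching the ethyl ester.

Step 6
Reactants: 11 ethyl (4E)-6-hydroxy-5-methylhex-4-enoate
Product: 12 ethyl (4E)-6-bromo-5-methylhex-4-enoate
Conditions: CBr4, PPh3, CH2Cl2, 0 °C
Reagents that add atoms: carbon tetrabromide BrC(Br)(Br)Br
Why: Appel bromination: the alkoxyphosphonium ion is displaced by bromide in an SN2 reaction at the primary carbon under neutral conditions, so neither allylic transposition nor loss of the E geometry is expected.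

Step 7
Reactants: 6 tert-butyl{[(2E,6E)-2,6-dimethyl-8-(phenylsulfonyl)octa-2,6-dien-1-yl]oxy}dimethylsilane; 12 ethyl (4E)-6-bromo-5-methylhex-4-enoate
Product: 14 racemic ethyl (4E,8E,12E)-14-[(tert-butyldimethylsilyl)oxy]-5,9,13-trimethyl-7-(phenylsulfonyl)tetradeca-4,8,12-trienoate, via lithiated sulfone 13 (not isolated)
Conditions: n-BuLi (1.05 equiv), THF, –78 °C; then 12 in THF, –78 → –40 °C; aq. NH4Cl
Reagents that add atoms: none
Why: n-BuLi removes a proton from C5' of 6 (α to sulfur and allylic), giving the sulfonyl-stabilised carbanion 13, which displaces bromide from the primary allylic carbon C4' of 12 in a direct SN2 reaction and so forms C4'–C5' (C6–C7 of 14). The closest known reaction type is the alkylation of lithiated prenyl- and geranyl-type phenyl sulfones with allylic halides, the standard way of joining terpenoid chains between two allylic carbons. No ring is closed. The single new stereocentre, the sulfonyl-bearing carbon, is formed without control as a racemate and is deleted in step 9, so nothing depends on it. Regioselectivity in the nucleophile (α over γ) follows from the charge being held next to sulfur and from the γ-carbon C7' being fully substituted; regioselectivity in the electrophile (SN2 over SN2') follows from the unhindered CH2Br and the absence of any metal that would ionise the bromide, the SN2' site C2' being a more hindered secondary sp2 carbon. Chemoselectivity over the ester rests on rate: displacement of a primary allylic bromide at –78 °C is much faster than addition to an ester carbonyl, and 13, derived from a carbon acid far more acidic than an ester α-CH, does not enolise the ester. Since neither allyl unit is ionised, C2'=C3' and C6'=C7' keep the E geometry of 12 and 6.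

Step 8
Reactants: 14 racemic ethyl (4E,8E,12E)-14-[(tert-butyldimethylsilyl)oxy]-5,9,13-trimethyl-7-(phenylsulfonyl)tetradeca-4,8,12-trienoate
Product: 15 racemic (4E,8E,12E)-14-[(tert-butyldimethylsilyl)oxy]-5,9,13-trimethyl-7-(phenylsulfonyl)tetradeca-4,8,12-trienoic acid
Conditions: LiOH, THF/EtOH/H2O, rt; dilute HCl to pH 4, 0 °C
Reagents that add atoms: lithium hydroxide [Li+].[OH-]
Why: Ester saponification; the free acid is needed because the hydride of step 9 would reduce an ester but leaves a lithium carboxylate alone, and the primary allylic silyl ether and the allylic sulfone are stable to LiOH at room temperature.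

Step 9
Reactants: 15 racemic (4E,8E,12E)-14-[(tert-butyldimethylsilyl)oxy]-5,9,13-trimethyl-7-(phenylsulfonyl)tetradeca-4,8,12-trienoic acid
Product: 17 (4E,8E,12E)-14-[(tert-butyldimethylsilyl)oxy]-5,9,13-trimethyltetradeca-4,8,12-trienoic acid, via lithium carboxylate of the sulfone acid 16 (not isolated)
Conditions: LiBHEt3 (4 equiv), PdCl2[Ph2P(CH2)3PPh2] (5 mol %), THF, 0 °C → rt; dilute HCl to pH 4, 0 °C
Reagents that add atoms: none
Why: Palladium-catalysed reductive desulfonylation of an allylic sulfone: the first equivalent of hydride converts the acid into carboxylate 16, zerovalent palladium formed in the flask ionises the C5'–S bond to a π-allyl complex, and hydride is delivered to the less substituted terminus C5' (a CH against the fully substituted C7'), so C6'=C7' stays in place. The bidentate phosphine favours fast, regioselective hydride transfer before syn/anti isomerisation, so the E geometry should be kept.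

Step 10
Reactants: 17 (4E,8E,12E)-14-[(tert-butyldimethylsilyl)oxy]-5,9,13-trimethyltetradeca-4,8,12-trienoic acid; 18 methyl salicylate
Product: 19 methyl 2-{[(4E,8E,12E)-14-[(tert-butyldimethylsilyl)oxy]-5,9,13-trimethyltetradeca-4,8,12-trienoyl]oxy}benzoate
Conditions: DCC, DMAP (cat.), CH2Cl2, 0 °C → rt
Reagents that add atoms: none
Why: Steglich esterification: the O-acylisourea from 17 and DCC is converted by DMAP into an acylpyridinium ion that acylates the hydrogen-bonded, weakly nucleophilic phenol of 18 under neutral conditions tolerated by the silyl ether and the 1,5-diene array.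

Step 11
Reactants: 19 methyl 2-{[(4E,8E,12E)-14-[(tert-butyldimethylsilyl)oxy]-5,9,13-trimethyltetradeca-4,8,12-trienoyl]oxy}benzoate
Product: 21 3-[(2E,6E,10E)-12-[(tert-butyldimethylsilyl)oxy]-3,7,11-trimethyldodeca-2,6,10-trien-1-yl]-4-hydroxy-2H-chromen-2-one, via lithium ester enolate 20 (not isolated)
Conditions: LiN(SiMe3)2 (3 equiv), THF, –78 → 0 °C; cold dilute HCl
Reagents that add atoms: none
Why: Intramolecular Claisen (Dieckmann-type) condensation: LiN(SiMe3)2 forms ester enolate 20 at the future C3, which attacks the neighbouring methyl ester in a 6-(enolendo)-exo-trig closure, forming C3–C4 with loss of methoxide. The excess base converts the product into its stabilised enolate, which drives the closure, and because the chain is on carbon from the start the O- versus C-alkylation problem of 4-hydroxycoumarins does not arise.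

Step 12
Reactants: 21 3-[(2E,6E,10E)-12-[(tert-butyldimethylsilyl)oxy]-3,7,11-trimethyldodeca-2,6,10-trien-1-yl]-4-hydroxy-2H-chromen-2-one
Product: 22 4-hydroxy-3-[(2E,6E,10E)-12-hydroxy-3,7,11-trimethyldodeca-2,6,10-trien-1-yl]-2H-chromen-2-one
Conditions: HF·pyridine, pyridine, THF, 0 °C → rt
Reagents that add atoms: none
Why: Fluoride cleaves the Si–O bond of the primary silyl ether; pyridine-buffered HF is chosen so that the acidic 4-hydroxyl group does not add across C2'=C3', and the lactone and olefins are inert.

Step 13
Reactants: 22 4-hydroxy-3-[(2E,6E,10E)-12-hydroxy-3,7,11-trimethyldodeca-2,6,10-trien-1-yl]-2H-chromen-2-one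
Product: 24 E-omega-benzoyloxyferulenol, (2E,6E,10E)-12-(4-hydroxy-2-oxo-2H-chromen-3-yl)-2,6,10-trimethyldodeca-2,6,10-trien-1-yl benzoate, via dibenzoate 23 (not isolated)
Conditions: BzCl (2.5 equiv), Et3N, DMAP (cat.), CH2Cl2, 0 °C; then morpholine, 0 °C; dilute HCl wash
Reagents that add atoms: benzoyl chloride O=C(Cl)c1ccccc1
Why: Acylation followed by selective aminolysis: excess acid chloride benzoylates both hydroxyl groups to give 23, whose O4 benzoate is a vinylogous mixed anhydride with the stabilised 4-oxidocoumarin as leaving group and is cleaved by a secondary amine at 0 °C, while the alkyl benzoate at C12' is inert to amines under these conditions.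

## Compound list

1 | geranyl bromide, (2E)-1-bromo-3,7-dimethylocta-2,6-diene | CC(C)=CCC/C(C)=C/CBr | starting material
2 | sodium benzenesulfinate | [Na+].[O-]S(=O)c1ccccc1 | starting material
3 | geranyl phenyl sulfone, [(2E)-3,7-dimethylocta-2,6-dien-1-yl] phenyl sulfone | CC(C)=CCC/C(C)=C/CS(=O)(=O)c1ccccc1 | intermediate
4 | (2E,6E)-2,6-dimethyl-8-(phenylsulfonyl)octa-2,6-dienal | O=C/C(C)=C/CC/C(C)=C/CS(=O)(=O)c1ccccc1 | intermediate (not isolated)
5 | (2E,6E)-2,6-dimethyl-8-(phenylsulfonyl)octa-2,6-dien-1-ol | OC/C(C)=C/CC/C(C)=C/CS(=O)(=O)c1ccccc1 | intermediate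
6 | tert-butyl{[(2E,6E)-2,6-dimethyl-8-(phenylsulfonyl)octa-2,6-dien-1-yl]oxy}dimethylsilane | O=S(=O)(C/C=C(\C)CC/C=C(\C)CO[Si](C)(C)C(C)(C)C)c1ccccc1 | intermediate
7 | 2-methylbut-3-en-2-ol | CC(C)(O)C=C | starting material
8 | 3-[(1-ethoxyethenyl)oxy]-3-methylbut-1-ene (mixed ketene acetal) | C=C(OCC)OC(C)(C)C=C | intermediate (not isolated)
9 | ethyl 5-methylhex-4-enoate | CCOC(=O)CCC=C(C)C | intermediate
10 | ethyl (4E)-5-methyl-6-oxohex-4-enoate | CCOC(=O)CC/C=C(\C)C=O | intermediate (not isolated)
11 | ethyl (4E)-6-hydroxy-5-methylhex-4-enoate | CCOC(=O)CC/C=C(\C)CO | intermediate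
12 | ethyl (4E)-6-bromo-5-methylhex-4-enoate | CCOC(=O)CC/C=C(\C)CBr | intermediate
13 | {(2E,6E)-8-[(tert-butyldimethylsilyl)oxy]-3,7-dimethyl-1-(phenylsulfonyl)octa-2,6-dien-1-yl}lithium (lithiated 6) | [Li]C(/C=C(\C)CC/C=C(\C)CO[Si](C)(C)C(C)(C)C)S(=O)(=O)c1ccccc1 | intermediate (not isolated)
14 | racemic ethyl (4E,8E,12E)-14-[(tert-butyldimethylsilyl)oxy]-5,9,13-trimethyl-7-(phenylsulfonyl)tetradeca-4,8,12-trienoate | CCOC(=O)CC/C=C(\C)CC(/C=C(\C)CC/C=C(\C)CO[Si](C)(C)C(C)(C)C)S(=O)(=O)c1ccccc1 | intermediate
15 | racemic (4E,8E,12E)-14-[(tert-butyldimethylsilyl)oxy]-5,9,13-trimethyl-7-(phenylsulfonyl)tetradeca-4,8,12-trienoic acid | OC(=O)CC/C=C(\C)CC(/C=C(\C)CC/C=C(\C)CO[Si](C)(C)C(C)(C)C)S(=O)(=O)c1ccccc1 | intermediate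
16 | lithium salt of 15 (racemic) | [Li+].[O-]C(=O)CC/C=C(\C)CC(/C=C(\C)CC/C=C(\C)CO[Si](C)(C)C(C)(C)C)S(=O)(=O)c1ccccc1 | intermediate (not isolated)
17 | (4E,8E,12E)-14-[(tert-butyldimethylsilyl)oxy]-5,9,13-trimethyltetradeca-4,8,12-trienoic acid | OC(=O)CC/C=C(\C)CC/C=C(\C)CC/C=C(\C)CO[Si](C)(C)C(C)(C)C | intermediate
18 | methyl salicylate | COC(=O)c1ccccc1O | starting material
19 | methyl 2-{[(4E,8E,12E)-14-[(tert-butyldimethylsilyl)oxy]-5,9,13-trimethyltetradeca-4,8,12-trienoyl]oxy}benzoate | COC(=O)c1ccccc1OC(=O)CC/C=C(\C)CC/C=C(\C)CC/C=C(\C)CO[Si](C)(C)C(C)(C)C | intermediate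
20 | lithium ester enolate of 19 (enolate geometry not specified) | COC(=O)c1ccccc1OC(O[Li])=CC/C=C(\C)CC/C=C(\C)CC/C=C(\C)CO[Si](C)(C)C(C)(C)C | intermediate (not isolated)
21 | 3-[(2E,6E,10E)-12-[(tert-butyldimethylsilyl)oxy]-3,7,11-trimethyldodeca-2,6,10-trien-1-yl]-4-hydroxy-2H-chromen-2-one | O=c1oc2ccccc2c(O)c1C/C=C(\C)CC/C=C(\C)CC/C=C(\C)CO[Si](C)(C)C(C)(C)C | intermediate
22 | 4-hydroxy-3-[(2E,6E,10E)-12-hydroxy-3,7,11-trimethyldodeca-2,6,10-trien-1-yl]-2H-chromen-2-one | O=c1oc2ccccc2c(O)c1C/C=C(\C)CC/C=C(\C)CC/C=C(\C)CO | intermediate
23 | (2E,6E,10E)-12-[4-(benzoyloxy)-2-oxo-2H-chromen-3-yl]-2,6,10-trimethyldodeca-2,6,10-trien-1-yl benzoate | O=c1oc2ccccc2c(OC(=O)c2ccccc2)c1C/C=C(\C)CC/C=C(\C)CC/C=C(\C)COC(=O)c1ccccc1 | intermediate (not isolated)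
24 | E-omega-benzoyloxyferulenol, (2E,6E,10E)-12-(4-hydroxy-2-oxo-2H-chromen-3-yl)-2,6,10-trimethyldodeca-2,6,10-trien-1-yl benzoate | C/C(=C\CC/C(C)=C/Cc1c(O)c2ccccc2oc1=O)CC/C=C(\C)COC(=O)c1ccccc1 | target

## Step count and risk

Total: 13 steps. Longest linear sequence: 10 steps (steps 1–3 or steps 4–6, then steps 7–13).

**Step 7 (key step).** The most likely failure is proton exchange between carbanion 13 and the still acidic product 14, leading to double alkylation and returned 6; on warming, acylation of 13 at the ester carbonyl could also set in. The fallback hides the carbonyl as a carboxylate. It sets out from 11, which is saponified with LiOH to (4E)-6-hydroxy-5-methylhex-4-enoic acid F1. F1 is brominated with PBr3 in Et2O at –10 °C, the aqueous work-up returning any acyl bromide to the acid, to give (4E)-6-bromo-5-methylhex-4-enoic acid F2. One equivalent of LiN(SiMe3)2 at –78 °C converts F2 into lithium (4E)-6-bromo-5-methylhex-4-enoate F3, which is added to 13. The carboxylate is inert to the carbanion, and alkylation followed by acidification should give sulfone acid 15 directly, where the route is rejoined with step 8 omitted.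

**Step 9.** The most likely failure is sluggish or uneven hydride transfer, because the substrate reacts as an aggregated lithium carboxylate. A long-lived π-allyl intermediate can equilibrate, which would move C6'=C7' to C5'=C6' or erode its E geometry. The fallback sets out from 14 and treats the neutral ester itself with excess LiBHEt3 and the same catalyst, accepting reduction of the ester. This should give (4E,8E,12E)-14-[(tert-butyldimethylsilyl)oxy]-5,9,13-trimethyltetradeca-4,8,12-trien-1-ol F4. F4 is oxidised with Dess–Martin periodinane to (4E,8E,12E)-14-[(tert-butyldimethylsilyl)oxy]-5,9,13-trimethyltetradeca-4,8,12-trienal F5, and a Pinnick oxidation (NaClO2, NaH2PO4, 2-methyl-2-butene) returns to the route at 17.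

**Step 11.** The most likely failure is fragmentation of aryl ester enolate 20 into a ketene and the phenoxide of 18 (E1cB), followed by unproductive consumption of the ketene, or intermolecular condensation. The fallback reverses the roles of the two esters. From 17, Me3SiCHN2 in MeOH gives methyl (4E,8E,12E)-14-[(tert-butyldimethylsilyl)oxy]-5,9,13-trimethyltetradeca-4,8,12-trienoate F6. Its lithium enolate (LiN(SiMe3)2, two equivalents, –78 °C) cannot lose alkoxide to form a ketene, and is C-acylated with 2-acetoxybenzoyl chloride to the racemic β-keto ester methyl (4E,8E,12E)-2-(2-acetoxybenzoyl)-14-[(tert-butyldimethylsilyl)oxy]-5,9,13-trimethyltetradeca-4,8,12-trienoate F7. K2CO3 in MeOH removes the acetate, and the liberated phenoxide lactonises onto the methyl ester, returning to the route at 21.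

**Step 13.** The most likely failure is imperfect discrimination in the aminolysis: the amine may add at C4 with displacement of the benzoyloxy group, or the O4 benzoate may be only partly cleaved. The fallback installs the benzoate before the acidic enol exists. From 19, HF·pyridine gives methyl 2-{[(4E,8E,12E)-14-hydroxy-5,9,13-trimethyltetradeca-4,8,12-trienoyl]oxy}benzoate F8. BzCl and pyridine give methyl 2-{[(4E,8E,12E)-14-(benzoyloxy)-5,9,13-trimethyltetradeca-4,8,12-trienoyl]oxy}benzoate F9. Closure with LiN(SiMe3)2 (2.2 equiv) in THF at –78 °C, quenched cold with acid, should give 24 directly; the remote benzoate is not attacked by the hindered amide base.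

**Step 2.** The most likely failure is incomplete conversion together with over-oxidation and minor attack at the allylic methylene positions, giving a mixture that is laborious to separate. The fallback builds the oxidised terminus by cleavage and olefination. From 3, one equivalent of mCPBA at 0 °C epoxidises the electron-rich distal olefin to racemic 2,2-dimethyl-3-[(3E)-3-methyl-5-(phenylsulfonyl)pent-3-en-1-yl]oxirane F10. HIO4 in aqueous THF cleaves it to (4E)-4-methyl-6-(phenylsulfonyl)hex-4-enal F11. The stabilised Wittig reagent Ph3P=C(Me)CO2Et gives ethyl (2E,6E)-2,6-dimethyl-8-(phenylsulfonyl)octa-2,6-dienoate F12 with E selectivity, and i-Bu2AlH at –78 °C returns to the route at 5.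

## Further compounds

F1 | step 7 | (4E)-6-hydroxy-5-methylhex-4-enoic acid | OC(=O)CC/C=C(\C)CO
F2 | step 7 | (4E)-6-bromo-5-methylhex-4-enoic acid | OC(=O)CC/C=C(\C)CBr
F3 | step 7 | lithium (4E)-6-bromo-5-methylhex-4-enoate | [Li+].[O-]C(=O)CC/C=C(\C)CBr
F4 | step 9 | (4E,8E,12E)-14-[(tert-butyldimethylsilyl)oxy]-5,9,13-trimethyltetradeca-4,8,12-trien-1-ol | OCCC/C=C(\C)CC/C=C(\C)CC/C=C(\C)CO[Si](C)(C)C(C)(C)C
F5 | step 9 | (4E,8E,12E)-14-[(tert-butyldimethylsilyl)oxy]-5,9,13-trimethyltetradeca-4,8,12-trienal | O=CCC/C=C(\C)CC/C=C(\C)CC/C=C(\C)CO[Si](C)(C)C(C)(C)C
F6 | step 11 | methyl (4E,8E,12E)-14-[(tert-butyldimethylsilyl)oxy]-5,9,13-trimethyltetradeca-4,8,12-trienoate | COC(=O)CC/C=C(\C)CC/C=C(\C)CC/C=C(\C)CO[Si](C)(C)C(C)(C)C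
F7 | step 11 | racemic methyl (4E,8E,12E)-2-(2-acetoxybenzoyl)-14-[(tert-butyldimethylsilyl)oxy]-5,9,13-trimethyltetradeca-4,8,12-trienoate | COC(=O)C(C/C=C(\C)CC/C=C(\C)CC/C=C(\C)CO[Si](C)(C)C(C)(C)C)C(=O)c1ccccc1OC(C)=O
F8 | step 13 | methyl 2-{[(4E,8E,12E)-14-hydroxy-5,9,13-trimethyltetradeca-4,8,12-trienoyl]oxy}benzoate | COC(=O)c1ccccc1OC(=O)CC/C=C(\C)CC/C=C(\C)CC/C=C(\C)CO
F9 | step 13 | methyl 2-{[(4E,8E,12E)-14-(benzoyloxy)-5,9,13-trimethyltetradeca-4,8,12-trienoyl]oxy}benzoate | COC(=O)c1ccccc1OC(=O)CC/C=C(\C)CC/C=C(\C)CC/C=C(\C)COC(=O)c1ccccc1
F10 | step 2 | racemic 2,2-dimethyl-3-[(3E)-3-methyl-5-(phenylsulfonyl)pent-3-en-1-yl]oxirane | CC1(C)OC1CC/C(C)=C/CS(=O)(=O)c1ccccc1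
F11 | step 2 | (4E)-4-methyl-6-(phenylsulfonyl)hex-4-enal | O=CCC/C(C)=C/CS(=O)(=O)c1ccccc1
F12 | step 2 | ethyl (2E,6E)-2,6-dimethyl-8-(phenylsulfonyl)octa-2,6-dienoate | CCOC(=O)/C(C)=C/CC/C(C)=C/CS(=O)(=O)c1ccccc1
A1 | alternative 1 | 3-[(2E,6E,10E)-12-[(tert-butyldimethylsilyl)oxy]-3,7,11-trimethyldodeca-2,6,10-trien-1-yl]-4-hydroxy-2H-chromen-2-one | O=c1oc2ccccc2c(O)c1C/C=C(\C)CC/C=C(\C)CC/C=C(\C)CO[Si](C)(C)C(C)(C)C
A2 | alternative 1 | methyl 2-{[(4E,8E,12E)-14-[(tert-butyldimethylsilyl)oxy]-5,9,13-trimethyltetradeca-4,8,12-trienoyl]oxy}benzoate | COC(=O)c1ccccc1OC(=O)CC/C=C(\C)CC/C=C(\C)CC/C=C(\C)CO[Si](C)(C)C(C)(C)C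
A3 | alternative 1 | (2E,6E)-farnesyl bromide, (2E,6E)-1-bromo-3,7,11-trimethyldodeca-2,6,10-triene | CC(C)=CCC/C(C)=C/CC/C(C)=C/CBr
A4 | alternative 2 | (4E,8E)-10-(4-methoxy-2-oxo-2H-chromen-3-yl)-N,N,4,8-tetramethyldeca-4,8-dienamide | COc1c(C/C=C(\C)CC/C=C(\C)CCC(=O)N(C)C)c(=O)oc2ccccc12
A5 | alternative 2 | racemic 3-[(2E)-6-hydroxy-3,7-dimethylocta-2,7-dien-1-yl]-4-methoxy-2H-chromen-2-one | COc1c(C/C=C(\C)CCC(O)C(C)=C)c(=O)oc2ccccc12
A6 | alternative 3 | 3-[(2E,6E,10E)-12-[(tert-butyldiphenylsilyl)oxy]-3,7,11-trimethyldodeca-2,6,10-trien-1-yl]-4-methoxy-2H-chromen-2-one | COc1c(C/C=C(\C)CC/C=C(\C)CC/C=C(\C)CO[Si](c3ccccc3)(c3ccccc3)C(C)(C)C)c(=O)oc2ccccc12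
A7 | alternative 3 | tert-butyl{[(2E,6E,10E)-11-iodo-2,6,10-trimethylundeca-2,6,10-trien-1-yl]oxy}diphenylsilane | I/C=C(\C)CC/C=C(\C)CC/C=C(\C)CO[Si](c1ccccc1)(c1ccccc1)C(C)(C)C
A8 | alternative 3 | 3-(bromomethyl)-4-methoxy-2H-chromen-2-one | COc1c(CBr)c(=O)oc2ccccc12
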